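## Retrosynthetic overview

1. Target ⇒ silyl ether 29 ⇒ B-alkyl Suzuki disconnection at C12–C13 into bicyclic diene 15 and the (E)-iodoalkene butenolide 27; in 27, C16 comes from an asymmetric propargylation of furan-3-carbaldehyde and the butenolide from the furan (singlet oxygen, then borohydride).
2. 15 ⇐ enol triflate 13 ⇐ trans-ketone 11 (C9 carbonyl beside quaternary C10, so only C8 can enolise) ⇐ dienone 10 ⇐ cis-fused enone 9.
3. 9 ⇐ iodo-enone 7 by closure of ring A between C1 and C10; 7 ⇐ (S)-carvone, whose six ring carbons become ring B, whose ring methyl becomes C17 on C8 and whose isopropenyl carbon becomes C4 with both methyl groups after MHAT coupling with acrolein (C3–C1).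
4. Enabling feature: C10 is the α′ carbon of the ring-B carbonyl C9 (the carbon that ends as the side-chain terminus of the C8=C9 alkene), and its neighbour C5 carries the C4 chain. C1 can therefore alkylate the enolate only on the face of the C5–C4 bond; carvone's stereocentre fixes quaternary C10 and is then itself re-set at C5 by dehydrogenation and hydrogenation.
5. Ring order: ring B from the chiral pool, ring A in step 5, butenolide ring from the furan in steps 14 and 15.

Key step: step 5

Assumption: the target is taken as the (5S,10S,13Z,16R) compound of the SMILES, with labdane-type locants (ring A = C1–C5, C10; ring B = C5–C10; C17 on C8, C18/C19 on C4, C20 on C10; chain C11–C16 with the hydroxymethyl group on C13); compounds 1, 4, 14, 16 and 17 are taken as commercial.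

## Route

Step 1
Reactants: 1 (S)-(+)-carvone
Product: 3 (5S,6R)-2,6-dimethyl-5-(prop-1-en-2-yl)cyclohex-2-en-1-one (trans-6-methylcarvone), via lithium enolate 2 (not isolated)
Conditions: LiN(iPr)2, THF, −78 °C; MeI, −78 → 0 °C
Reagents that add atoms: methyl iodide, CI
Why: Kinetic α′-deprotonation of the cross-conjugated enone and SN2 methylation (enolate alkylation) should occur mainly anti to the isopropenyl group, and the selectivity at this centre is unimportant because it is planarised again in step 5.

Step 2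
Reactants: 3 trans-6-methylcarvone; 4 acrolein
Product: 5 4-[(1S,2R)-2,4-dimethyl-3-oxocyclohex-4-en-1-yl]-4-methylpentanal
Conditions: Fe(acac)3 (30 mol %), PhSiH3, EtOH, 60 °C
Reagents that add atoms: none
Why: Hydrogen-atom transfer from an iron hydride to the 1,1-disubstituted isopropenyl group (Mukaiyama-type MHAT) should give the tertiary radical, which adds to acrolein (Giese-type reductive olefin coupling) and so creates C4 with both methyl groups and the C3–C1 chain, while the electron-poor trisubstituted enone is a poor hydrogen-atom acceptor; no stereocentre is formed.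

Step 3
Reactants: 5 keto aldehyde
Product: 6 (5S,6R)-5-(5-hydroxy-2-methylpentan-2-yl)-2,6-dimethylcyclohex-2-en-1-one
Conditions: NaBH4 (0.3 equiv), EtOH/CH2Cl2, −78 °C
Reagents that add atoms: none
Why: Borohydride reduction at low temperature should be selective for the aldehyde over the hindered conjugated ketone.

Step 4
Reactants: 6 keto alcohol
Product: 7 (5S,6R)-5-(5-iodo-2-methylpentan-2-yl)-2,6-dimethylcyclohex-2-en-1-one
Conditions: I2, PPh3, imidazole, CH2Cl2, 0 → 23 °C
Reagents that add atoms: iodine, [I][I]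
Why: Appel-type iodination of the primary alcohol through the alkoxyphosphonium salt and SN2 displacement by iodide leaves the enone untouched.

Step 5
Reactants: 7 iodo-enone
Product: 9 (4aR,8aS)-2,5,5,8a-tetramethyl-4a,5,6,7,8,8a-hexahydronaphthalen-1(4H)-one (cis-fused enone), via lithium dienolate 8 (not isolated)
Conditions: LiN(iPr)2, THF, −78 °C; DMPU, −78 → 23 °C
Reagents that add atoms: none
Why: LiN(iPr)2 removes the only α′ hydrogen (at C10) to give the cross-conjugated lithium dienolate 8, whose C10 displaces the primary iodide at C1 in an intramolecular SN2 reaction; the closest known reaction type is the alkylation of α′-enolates of 6-alkylcarvones and the intramolecular enolate alkylations that give fused bicyclic ketones. Ring A is closed in the 6-(enolendo)-exo-tet mode. The new quaternary stereocentre C10 is controlled by C5 of carvone: the bond must form along the p-orbital axis of the endocyclic C9=C10 enolate, and the chain anchored through C4 at the neighbouring C5 can reach that axis only on the face of the C5–C4 bond (a trans closure would need a C4–C5–C10–C1 dihedral angle of about 120–180°), so only the cis-fused product with the C10 methyl syn to H-5 can form and C10 obtains the S configuration of the target. The step needs α′- over γ-deprotonation and C- over O-alkylation; the first is secured by the kinetic amide base at low temperature, the second by ring size, because O-alkylation would need an eight-membered ring. Both C10 epimers of 7 converge on the same enolate.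

Step 6
Reactants: 9 cis-fused enone
Product: 10 (8aS)-2,5,5,8a-tetramethyl-6,7,8,8a-tetrahydronaphthalen-1(5H)-one (linear dienone, C5=C6 and C7=C8)
Conditions: chloranil, t-BuOH, reflux
Reagents that add atoms: none
Why: Quinone dehydrogenation of the enone through its extended dienol (hydride abstraction from C5), a known way from cyclohexenones to linear dienones, can only give this dienone because C10 is quaternary, and it erases the C5 centre after it has relayed its chirality to C10.

Step 7
Reactants: 10 dienone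
Product: 11 (4aS,8aS)-2,5,5,8a-tetramethyloctahydronaphthalen-1(2H)-one (trans-fused; both C2 epimers)
Conditions: H2 (4 atm), Pd/C, EtOAc, 23 °C
Reagents that add atoms: none
Why: Heterogeneous hydrogenation reduces both C=C bonds and should deliver hydrogen to C5 from the α face, opposite to the two syn-axial methyl groups on C10 and C4 (as in the hydrogenation of 4,4-dimethyl-Δ5 steroids), which sets the trans ring fusion (5S); the C8 epimers converge in step 8.

Step 8
Reactants: 11 trans-ketone
Product: 13 (4aS,8aS)-2,5,5,8a-tetramethyl-3,4,4a,5,6,7,8,8a-octahydronaphthalen-1-yl trifluoromethanesulfonate, via potassium enolate 12 (not isolated)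
Conditions: KN(SiMe3)2, THF, −78 → 0 °C; PhNTf2, 0 → 23 °C
Reagents that add atoms: N-phenylbis(trifluoromethanesulfonimide), O=S(=O)(N(c1ccccc1)S(=O)(=O)C(F)(F)F)C(F)(F)F
Why: Because C10 is quaternary the ketone can enolise only toward C8, so deprotonation and O-sulfonylation (enol triflate formation, as for 2,2,6-trimethylcyclohexanone) should give the tetrasubstituted C8=C9 enol triflate regiospecifically.

Step 9
Reactants: 13 enol triflate; 14 tributyl(vinyl)stannane
Product: 15 (4aS,8aS)-1-ethenyl-2,5,5,8a-tetramethyl-3,4,4a,5,6,7,8,8a-octahydronaphthalene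
Conditions: Pd(PPh3)4 (5 mol %), LiCl, THF, 65 °C
Reagents that add atoms: none
Why: Stille cross-coupling of a hindered cyclohexenyl triflate with a small vinylstannane, with chloride to assist transmetalation, installs C11 and C12 without touching the stereocentres.

Step 10
Reactants: 16 furan-3-carbaldehyde; 17 allenylboronic acid pinacol ester
Product: 19 (1R)-1-(furan-3-yl)but-3-yn-1-ol, via borate ester 18 (not isolated)
Conditions: (R)-TRIP phosphoric acid (5 mol %), 4 Å MS, toluene, −20 °C; aq. work-up
Reagents that add atoms: none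
Why: Chiral phosphoric acid-catalysed propargylation of the aldehyde by the allenylboronate through a six-membered chair transition state (SE2′) sets C16, the catalyst enantiomer being the one that shields the aldehyde face leading to the S carbinol, so that the R carbinol forms.

Step 11
Reactants: 19 homopropargylic alcohol
Product: 20 tert-butyl{[(1R)-1-(furan-3-yl)but-3-yn-1-yl]oxy}dimethylsilane
Conditions: TBSCl, imidazole, DMF, 23 °C
Reagents that add atoms: tert-butyldimethylsilyl chloride, CC(C)(C)[Si](C)(C)Cl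
Why: Standard silylation protects the secondary carbinol against the organolithium, tin hydride and borohydride steps that follow.

Step 12
Reactants: 20 silyl ether
Product: 22 (5R)-5-[(tert-butyldimethylsilyl)oxy]-5-(furan-3-yl)pent-2-yn-1-ol, via lithium acetylide 21 (not isolated)
Conditions: n-BuLi, THF, −78 °C; (CH2O)n, −78 → 23 °C; H2O
Reagents that add atoms: paraformaldehyde (as formaldehyde), C=O
Why: Deprotonation of the terminal alkyne (far more acidic than the furan C–H) and 1,2-addition of the acetylide to formaldehyde supplies the hydroxymethyl carbon on C13.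

Step 13
Reactants: 22 propargylic alcohol
Product: 24 (2E,5R)-5-[(tert-butyldimethylsilyl)oxy]-5-(furan-3-yl)-2-iodopent-2-en-1-ol, via vinylstannane 23 (not isolated)
Conditions: Bu3SnH, Mo(CO)3(CNtBu)3 (2 mol %), hydroquinone (cat.), THF, 55 °C; then I2, CH2Cl2, 0 °C
Reagents that add atoms: iodine, [I][I]
Why: Molybdenum-catalysed hydrostannation should add H and Sn syn with tin on the carbon next to the CH2OH group, and iododestannylation with retention then gives the E iodide in which the hydroxymethyl group is cis to C15, the geometry of the target alkene.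

Step 14
Reactants: 24 furyl iodoalkene
Product: 26 4-[(1R,3E)-1-[(tert-butyldimethylsilyl)oxy]-5-hydroxy-4-iodopent-3-en-1-yl]-5-hydroxyfuran-2(5H)-one (lactol epimers), via endoperoxide 25 (not isolated)
Conditions: O2, hν (visible), rose bengal (cat.), iPr2NEt, CH2Cl2, −78 °C
Reagents that add atoms: dioxygen, O=O
Why: [4+2] Cycloaddition of singlet oxygen to the furan and base-induced (Kornblum–DeLaMare) opening of the endoperoxide, in which the hindered amine removes the bridgehead hydrogen remote from the substituent, should give the 4-substituted 5-hydroxybutenolide, the iodoalkene being too electron-poor to react.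

Step 15
Reactants: 26 hydroxybutenolide
Product: 27 4-[(1R,3E)-1-[(tert-butyldimethylsilyl)oxy]-5-hydroxy-4-iodopent-3-en-1-yl]furan-2(5H)-one
Conditions: NaBH4, MeOH, 0 °C; then dil. HCl
Reagents that add atoms: none
Why: Borohydride reduces the open-chain aldehyde form of the lactol and the resulting Z hydroxy acid lactonises on acidification to the 4-substituted butenolide.

Step 16
Reactants: 15 bicyclic diene; 27 iodoalkene butenolide
Product: 29 4-[(1R,3Z)-1-[(tert-butyldimethylsilyl)oxy]-4-(hydroxymethyl)-6-[(4aS,8aS)-2,5,5,8a-tetramethyl-3,4,4a,5,6,7,8,8a-octahydronaphthalen-1-yl]hex-3-en-1-yl]furan-2(5H)-one, via alkylborane 28 (not isolated)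
Conditions: 9-BBN, THF, 0 → 23 °C; then 27, PdCl2(dppf) (5 mol %), AsPh3, aq. K3PO4, DMF, 23 °C
Reagents that add atoms: none
Why: 9-BBN hydroborates only the monosubstituted vinyl group (the tetrasubstituted C8=C9 bond is inert) and B-alkyl Suzuki–Miyaura coupling with the vinyl iodide proceeds with retention of alkene geometry, forming C12–C13 and the Z trisubstituted alkene.

Step 17
Reactants: 29 silyl ether
Product: 30 CNP0224983.2 (target)
Conditions: HF·pyridine, THF, 0 → 23 °C
Reagents that add atoms: none
Why: Fluoride cleavage of the secondary silyl ether under mildly acidic conditions should leave the butenolide, the allylic alcohol and both alkenes untouched.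

## Compound list

1 | (S)-(+)-carvone | CC1=CC[C@@H](CC1=O)C(C)=C | starting material
2 | lithium (3S)-6-methyl-3-(prop-1-en-2-yl)cyclohexa-1,5-dien-1-olate | CC1=CC[C@@H](C=C1O[Li])C(C)=C | intermediate
3 | (5S,6R)-2,6-dimethyl-5-(prop-1-en-2-yl)cyclohex-2-en-1-one (major epimer drawn) | CC1=CC[C@@H]([C@@H](C)C1=O)C(C)=C | intermediate
4 | acrolein | C=CC=O | starting material
5 | 4-[(1S,2R)-2,4-dimethyl-3-oxocyclohex-4-en-1-yl]-4-methylpentanal | CC1=CC[C@@H]([C@@H](C)C1=O)C(C)(C)CCC=O | intermediate
6 | (5S,6R)-5-(5-hydroxy-2-methylpentan-2-yl)-2,6-dimethylcyclohex-2-en-1-one | CC1=CC[C@@H]([C@@H](C)C1=O)C(C)(C)CCCO | intermediate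
7 | (5S,6R)-5-(5-iodo-2-methylpentan-2-yl)-2,6-dimethylcyclohex-2-en-1-one | CC1=CC[C@@H]([C@@H](C)C1=O)C(C)(C)CCCI | intermediate
8 | lithium (3R)-3-(5-iodo-2-methylpentan-2-yl)-2,6-dimethylcyclohexa-1,5-dien-1-olate | CC1=CC[C@@H](C(C)=C1O[Li])C(C)(C)CCCI | intermediate
9 | (4aR,8aS)-2,5,5,8a-tetramethyl-4a,5,6,7,8,8a-hexahydronaphthalen-1(4H)-one | CC1=CC[C@@H]2C(C)(C)CCC[C@]2(C)C1=O | intermediate
10 | (8aS)-2,5,5,8a-tetramethyl-6,7,8,8a-tetrahydronaphthalen-1(5H)-one | CC1=CC=C2C(C)(C)CCC[C@]2(C)C1=O | intermediate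
11 | (4aS,8aS)-2,5,5,8a-tetramethyloctahydronaphthalen-1(2H)-one (C2 epimers) | CC1CC[C@H]2C(C)(C)CCC[C@]2(C)C1=O | intermediate
12 | potassium (4aS,8aS)-2,5,5,8a-tetramethyl-3,4,4a,5,6,7,8,8a-octahydronaphthalen-1-olate | CC1=C(O[K])[C@@]2(C)CCCC(C)(C)[C@@H]2CC1 | intermediate
13 | (4aS,8aS)-2,5,5,8a-tetramethyl-3,4,4a,5,6,7,8,8a-octahydronaphthalen-1-yl trifluoromethanesulfonate | CC1=C(OS(=O)(=O)C(F)(F)F)[C@@]2(C)CCCC(C)(C)[C@@H]2CC1 | intermediate
14 | tributyl(vinyl)stannane | C=C[Sn](CCCC)(CCCC)CCCC | starting material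
15 | (4aS,8aS)-1-ethenyl-2,5,5,8a-tetramethyl-3,4,4a,5,6,7,8,8a-octahydronaphthalene | CC1=C(C=C)[C@@]2(C)CCCC(C)(C)[C@@H]2CC1 | intermediate
16 | furan-3-carbaldehyde | O=Cc1ccoc1 | starting material
17 | allenylboronic acid pinacol ester | C=C=CB1OC(C)(C)C(C)(C)O1 | starting material
18 | 2-{[(1R)-1-(furan-3-yl)but-3-yn-1-yl]oxy}-4,4,5,5-tetramethyl-1,3,2-dioxaborolane | C#CC[C@@H](OB1OC(C)(C)C(C)(C)O1)c1ccoc1 | intermediate
19 | (1R)-1-(furan-3-yl)but-3-yn-1-ol | C#CC[C@@H](O)c1ccoc1 | intermediate
20 | tert-butyl{[(1R)-1-(furan-3-yl)but-3-yn-1-yl]oxy}dimethylsilane | C#CC[C@@H](O[Si](C)(C)C(C)(C)C)c1ccoc1 | intermediate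
21 | {(4R)-4-[(tert-butyldimethylsilyl)oxy]-4-(furan-3-yl)but-1-yn-1-yl}lithium | [Li]C#CC[C@@H](O[Si](C)(C)C(C)(C)C)c1ccoc1 | intermediate
22 | (5R)-5-[(tert-butyldimethylsilyl)oxy]-5-(furan-3-yl)pent-2-yn-1-ol | OCC#CC[C@@H](O[Si](C)(C)C(C)(C)C)c1ccoc1 | intermediate
23 | (2E,5R)-5-[(tert-butyldimethylsilyl)oxy]-5-(furan-3-yl)-2-(tributylstannyl)pent-2-en-1-ol | CCCC[Sn](CCCC)(CCCC)/C(=C/C[C@@H](O[Si](C)(C)C(C)(C)C)c1ccoc1)CO | intermediate
24 | (2E,5R)-5-[(tert-butyldimethylsilyl)oxy]-5-(furan-3-yl)-2-iodopent-2-en-1-ol | I/C(=C/C[C@@H](O[Si](C)(C)C(C)(C)C)c1ccoc1)CO | intermediate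
25 | (2E,5R)-5-[(tert-butyldimethylsilyl)oxy]-2-iodo-5-(2,3,7-trioxabicyclo[2.2.1]hept-5-en-5-yl)pent-2-en-1-ol | I/C(=C/C[C@@H](O[Si](C)(C)C(C)(C)C)C1=CC2OOC1O2)CO | intermediate
26 | 4-[(1R,3E)-1-[(tert-butyldimethylsilyl)oxy]-5-hydroxy-4-iodopent-3-en-1-yl]-5-hydroxyfuran-2(5H)-one | I/C(=C/C[C@@H](O[Si](C)(C)C(C)(C)C)C1=CC(=O)OC1O)CO | intermediate
27 | 4-[(1R,3E)-1-[(tert-butyldimethylsilyl)oxy]-5-hydroxy-4-iodopent-3-en-1-yl]furan-2(5H)-one | I/C(=C/C[C@@H](O[Si](C)(C)C(C)(C)C)C1=CC(=O)OC1)CO | intermediate
28 | 9-{2-[(4aS,8aS)-2,5,5,8a-tetramethyl-3,4,4a,5,6,7,8,8a-octahydronaphthalen-1-yl]ethyl}-9-borabicyclo[3.3.1]nonane | CC1=C(CCB3C4CCCC3CCC4)[C@@]2(C)CCCC(C)(C)[C@@H]2CC1 | intermediate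
29 | 4-[(1R,3Z)-1-[(tert-butyldimethylsilyl)oxy]-4-(hydroxymethyl)-6-[(4aS,8aS)-2,5,5,8a-tetramethyl-3,4,4a,5,6,7,8,8a-octahydronaphthalen-1-yl]hex-3-en-1-yl]furan-2(5H)-one | CC1=C(CC/C(=C/C[C@@H](O[Si](C)(C)C(C)(C)C)C2=CC(=O)OC2)CO)[C@@]2(C)CCCC(C)(C)[C@@H]2CC1 | intermediate
30 | CNP0224983.2, 4-[(1R,3Z)-1-hydroxy-4-(hydroxymethyl)-6-[(4aS,8aS)-2,5,5,8a-tetramethyl-3,4,4a,5,6,7,8,8a-octahydronaphthalen-1-yl]hex-3-en-1-yl]furan-2(5H)-one | CC1=C(CC/C(=C/C[C@@H](O)C2=CC(=O)OC2)CO)[C@@]2(C)CCCC(C)(C)[C@@H]2CC1 | target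

## Step count and risks

Total step count: 17. Longest linear sequence: 11 steps (steps 1–9, 16 and 17, from (S)-carvone).

Steps most likely to fail:

Step 2. The tertiary radical may be reduced before it adds (net hydrogenation of the isopropenyl group), acrolein may oligomerise, or the adduct enolate may be captured by the ring ketone in an aldol reaction. The fallback sets out from 3 and comes back at 6. Markovnikov addition of HBr in acetic acid at 0 °C should give the tertiary bromide (5S,6R)-5-(2-bromopropan-2-yl)-2,6-dimethylcyclohex-2-en-1-one F1. Keck radical allylation (allyltributylstannane, AIBN, benzene, 80 °C) should then give (5S,6R)-2,6-dimethyl-5-(2-methylpent-4-en-2-yl)cyclohex-2-en-1-one F2. Hydroboration of its terminal alkene with 9-BBN and oxidation with NaBO3 (the hindered enone is left) should give 6.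

Step 6. Hydride abstraction from the hindered C5–H by the quinone may be too slow, so that the enone is recovered or degraded on prolonged heating. The fallback sets out from 9 and comes back at 10. TBSOTf and Et3N should give the extended silyl dienol ether tert-butyldimethyl{[(4aR,8aS)-2,5,5,8a-tetramethyl-4a,5,6,7,8,8a-hexahydronaphthalen-1-yl]oxy}silane F3; only the C6 hydrogens are available, since C10 is quaternary. Saegusa–Ito oxidation with Pd(OAc)2 in MeCN should then give 10 through β-hydride elimination of H-5.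

Step 16. The aqueous base may open or isomerise the butenolide, or the alkylborane may be protodeboronated before transmetalation. The fallback sets out from 15 and 24 and comes back at 29. The same hydroboration (alkylborane 28) and coupling with the base-stable furyl iodide 24 should give the furan 3-{(1R,3Z)-1-[(tert-butyldimethylsilyl)oxy]-4-(hydroxymethyl)-6-[(4aS,8aS)-2,5,5,8a-tetramethyl-3,4,4a,5,6,7,8,8a-octahydronaphthalen-1-yl]hex-3-en-1-yl}furan F4. Singlet-oxygen oxidation under the conditions of step 14 at −78 °C (the furan should react faster than the hindered tetrasubstituted alkene) should give the hydroxybutenolide 4-{(1R,3Z)-1-[(tert-butyldimethylsilyl)oxy]-4-(hydroxymethyl)-6-[(4aS,8aS)-2,5,5,8a-tetramethyl-3,4,4a,5,6,7,8,8a-octahydronaphthalen-1-yl]hex-3-en-1-yl}-5-hydroxyfuran-2(5H)-one F5. Borohydride reduction as in step 15 should then give 29.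

## Further compounds

F1 | step 2 | (5S,6R)-5-(2-bromopropan-2-yl)-2,6-dimethylcyclohex-2-en-1-one | CC1=CC[C@@H]([C@@H](C)C1=O)C(C)(C)Br
F2 | step 2 | (5S,6R)-2,6-dimethyl-5-(2-methylpent-4-en-2-yl)cyclohex-2-en-1-one | CC1=CC[C@@H]([C@@H](C)C1=O)C(C)(C)CC=C
F3 | step 6 | tert-butyldimethyl{[(4aR,8aS)-2,5,5,8a-tetramethyl-4a,5,6,7,8,8a-hexahydronaphthalen-1-yl]oxy}silane | CC1=C(O[Si](C)(C)C(C)(C)C)[C@@]2(C)CCCC(C)(C)[C@H]2C=C1
F4 | step 16 | 3-{(1R,3Z)-1-[(tert-butyldimethylsilyl)oxy]-4-(hydroxymethyl)-6-[(4aS,8aS)-2,5,5,8a-tetramethyl-3,4,4a,5,6,7,8,8a-octahydronaphthalen-1-yl]hex-3-en-1-yl}furan | CC1=C(CC/C(=C/C[C@@H](O[Si](C)(C)C(C)(C)C)c2ccoc2)CO)[C@@]2(C)CCCC(C)(C)[C@@H]2CC1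
F5 | step 16 | 4-{(1R,3Z)-1-[(tert-butyldimethylsilyl)oxy]-4-(hydroxymethyl)-6-[(4aS,8aS)-2,5,5,8a-tetramethyl-3,4,4a,5,6,7,8,8a-octahydronaphthalen-1-yl]hex-3-en-1-yl}-5-hydroxyfuran-2(5H)-one | CC1=C(CC/C(=C/C[C@@H](O[Si](C)(C)C(C)(C)C)C2=CC(=O)OC2O)CO)[C@@]2(C)CCCC(C)(C)[C@@H]2CC1
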